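**Retrosynthetic overview**
- Feature: the only ring to be built is the oxirane O1–C2–C3H2. Its quaternary C2, the single stereocentre, carries the benzene ring and a CH2OAc arm, so the target is the O-acetate of a 2-arylglycidol.
- Disconnection A (final flask): the acetate C–O bond, then O1–C2 and O1–C3 together, back to the 2-arylallyl alcohol. Its hydroxyl steers a tartrate–titanium oxygen transfer, and both isobutyrates are already in place.
- Disconnection B: the aryl–C2 bond, by a base-free Stille coupling of an aryl iodide bis(isobutyrate) with 2-(tributylstannyl)prop-2-en-1-ol.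
- Fragments: methyl 3-hydroxy-4-iodobenzoate (reduction, then double acylation with isobutyryl chloride) and propargyl alcohol (hydrostannation).
- Ring order: the benzene ring is bought. The oxirane is the only ring formed and is closed in the last flask.

Key step: step 5

Remark on the chemistry: in the target C2 is (S) (O1 > CH2OAc > C3H2 > aryl). The free epoxy alcohol of the same shape is (R) (O1 > C3H2 > CH2OH > aryl), so the epoxidation has to deliver the (R)-glycidol.

**Step 1**
Reactants: 1 methyl 3-hydroxy-4-iodobenzoate
Product: 2 5-(hydroxymethyl)-2-iodophenol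
Conditions: i-Bu2AlH (3.5 equiv), THF, −78 to 0 °C; then aq potassium sodium tartrate
Reagents that add atoms: none
Why: Hydride reduction of an ester with i-Bu2AlH, in which the first equivalent is spent on the phenol O–H, the next two take the ester through the aldehyde to the benzylic alkoxide, and the C–I bond is not attacked at or below 0 °C.

**Step 2**
Reactants: 2 5-(hydroxymethyl)-2-iodophenol; 3 isobutyryl chloride
Product: 4 2-iodo-5-[(isobutyryloxy)methyl]phenyl isobutyrate
Conditions: 3 (2.4 equiv), Et3N (3 equiv), DMAP (5 mol%), CH2Cl2, 0 °C to rt
Reagents that add atoms: isobutyryl chloride (3), CC(C)C(=O)Cl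
Why: DMAP-catalysed O-acylation through the acylpyridinium ion esterifies the phenol and the primary benzylic alcohol alike, while the aryl iodide is inert.

**Step 3**
Reactants: 5 propargyl alcohol (prop-2-yn-1-ol)
Product: 6 2-(tributylstannyl)prop-2-en-1-ol
Conditions: Bu3SnH (1.1 equiv, slow addition), PdCl2(PPh3)2 (2 mol%), THF, 0 °C to rt; chromatography on Et3N-deactivated silica
Reagents that add atoms: tributyltin hydride, CCCC[SnH](CCCC)CCCC
Why: Palladium-catalysed syn hydrostannation of a terminal alkyne, in which the inductively withdrawing propargylic oxygen steers tin in good part to the internal carbon, so 6 should form beside its terminal-tin regioisomer and is separated from it by chromatography.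

**Step 4**
Reactants: 4 2-iodo-5-[(isobutyryloxy)methyl]phenyl isobutyrate; 6 2-(tributylstannyl)prop-2-en-1-ol
Product: 7 2-{2-(isobutyryloxy)-4-[(isobutyryloxy)methyl]phenyl}prop-2-en-1-ol
Conditions: Pd2(dba)3 (2.5 mol%), AsPh3 (20 mol%), CuI (10 mol%), degassed NMP, rt to 45 °C
Reagents that add atoms: none
Why: Stille cross-coupling, in which the aryl iodide adds to zerovalent palladium near room temperature, AsPh3 and CuI speed up transmetalation of the hindered 1-substituted vinylstannane (which curbs cine substitution), and the absence of base, fluoride and strong heating should leave both esters and the free allylic hydroxyl where they are.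

**Step 5**
Reactants: 7 2-{2-(isobutyryloxy)-4-[(isobutyryloxy)methyl]phenyl}prop-2-en-1-ol
Product: 9 [(2S)-2-{2-(isobutyryloxy)-4-[(isobutyryloxy)methyl]phenyl}oxiran-2-yl]methyl acetate (target), via (R)-epoxy alcohol 8 (not isolated)
Conditions: Ti(OiPr)4 (5 mol%), D-(−)-diisopropyl tartrate (6 mol%), t-BuOOH (1.5 equiv, anhydrous, decane), powdered 4 Å MS, CH2Cl2, −20 °C; then P(OMe)3 (0.5 equiv), −20 °C; then Ac2O (2 equiv), Et3N (2.5 equiv), DMAP (5 mol%), −20 to 0 °C
Reagents that add atoms: tert-butyl hydroperoxide, CC(C)(C)OO; acetic anhydride, CC(=O)OC(C)=O
Why: Sharpless–Katsuki asymmetric epoxidation in its catalytic, sieve-assisted form with in situ derivatisation of the glycidol: 7 and t-BuOOH replace isopropoxide on one tetravalent titanium of the dimeric titanium–tartrate complex, and the distal peroxide oxygen passes to the C2=C3 π bond through a spiro transition state. O1–C2 and O1–C3 form in this one concerted [2+1] oxygen-atom transfer, which is the mode of closure of the oxirane, the only ring made. The quaternary stereocentre C2 is set by the tartrate alone: D-(−)-tartrates turn allyl alcohol, methallyl alcohol and 2-arylallyl alcohols into the (R)-glycidols, which here means oxygen delivery to the Re face of C2 and formation of (R)-8. The step needs face selectivity at a 1,1-disubstituted alkene, secured by the covalent Ti–O anchor of the CH2OH group that sits on C2 itself, and chemoselectivity for the alkene over the two esters, secured by −20 °C and the α-branched, slowly transesterified isobutyryl groups. It also needs the benzylic tertiary oxirane to outlast the Lewis acid, which the low titanium loading, the sieves and the weakly donating acyloxy-substituted arene (slow ionisation of C2–O1) should allow. Once P(OMe)3 has reduced the surplus hydroperoxide, DMAP-catalysed acetylation caps the primary hydroxyl before acyl migration or ring opening sets in; no bond at C2 is touched, and the descriptor turns from (R) to (S) only because CH2OAc outranks the ring CH2 whereas CH2OH does not.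

**Compound list**
1 | methyl 3-hydroxy-4-iodobenzoate | COC(=O)c1ccc(I)c(O)c1 | starting material
2 | 5-(hydroxymethyl)-2-iodophenol | OCc1ccc(I)c(O)c1 | intermediate
3 | isobutyryl chloride | CC(C)C(=O)Cl | starting material
4 | 2-iodo-5-[(isobutyryloxy)methyl]phenyl isobutyrate | CC(C)C(=O)OCc1ccc(I)c(OC(=O)C(C)C)c1 | intermediate
5 | propargyl alcohol | C#CCO | starting material
6 | 2-(tributylstannyl)prop-2-en-1-ol | OCC(=C)[Sn](CCCC)(CCCC)CCCC | intermediate
7 | 2-{2-(isobutyryloxy)-4-[(isobutyryloxy)methyl]phenyl}prop-2-en-1-ol | OCC(=C)c1ccc(COC(=O)C(C)C)cc1OC(=O)C(C)C | intermediate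
8 | [(2R)-2-{2-(isobutyryloxy)-4-[(isobutyryloxy)methyl]phenyl}oxiran-2-yl]methanol | OC[C@]1(c2ccc(COC(=O)C(C)C)cc2OC(=O)C(C)C)CO1 | intermediate
9 | [(2S)-2-{2-(isobutyryloxy)-4-[(isobutyryloxy)methyl]phenyl}oxiran-2-yl]methyl acetate (CNP0151517.1) | CC(=O)OC[C@]1(c2ccc(COC(=O)C(C)C)cc2OC(=O)C(C)C)CO1 | target

**Total step count:** 5
**Longest linear sequence:** 4 steps (1 → 2 → 4 → 7 → 9, that is steps 1, 2, 4 and 5)

**Steps most likely to fail**

1. Step 5. Three processes may spoil it:
   - titanium-alkoxide-induced opening of the benzylic oxirane;
   - migration of the phenolic isobutyryl group to the neighbouring primary alkoxide;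
   - incomplete facial selectivity.

   The fallback sets out from 7 and comes back at 9, and it never exposes a free hydroxyl next to the oxirane or to a Lewis acid. Acetylation of 7 (Ac2O, Et3N, DMAP, CH2Cl2, 0 °C) should give 2-{2-(isobutyryloxy)-4-[(isobutyryloxy)methyl]phenyl}allyl acetate F1. Undirected Prilezhaev epoxidation with mCPBA buffered by NaHCO3 should give the racemic [2-{2-(isobutyryloxy)-4-[(isobutyryloxy)methyl]phenyl}oxiran-2-yl]methyl acetate F2. Preparative supercritical-fluid chromatography on a polysaccharide chiral phase then separates the enantiomers. The (S)-enantiomer 9 is identified by chiroptical comparison with enriched material from step 5.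

2. Step 4. Slow transmetalation of the hindered vinylstannane may open the way to cine substitution, protodestannylation or homocoupling, and the product may suffer an O-to-O acyl shift on prolonged warming. The fallback sets out from 2 and comes back at 7. It puts a base-tolerant coupling before the acylation and installs the allylic oxygen by C–H oxidation.
   - Suzuki–Miyaura coupling of 2 with isopropenylboronic acid pinacol ester (Pd(dppf)Cl2, K2CO3, dioxane/H2O, 80 °C) should give 5-(hydroxymethyl)-2-(prop-1-en-2-yl)phenol F3.
   - Double acylation with 3 under the conditions of step 2 should give 5-[(isobutyryloxy)methyl]-2-(prop-1-en-2-yl)phenyl isobutyrate F4.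
   - Catalytic SeO2 with t-BuOOH in CH2Cl2 then hydroxylates the only allylic methyl group by the ene/[2,3]-sigmatropic sequence of the Riley oxidation and delivers 7.

3. Step 3. Regiocontrol in the H–Sn addition may be poor, and stannane may be lost by protodestannylation during the chromatographic separation. The fallback sets out from 5 and comes back at 6, and it fixes the regiochemistry by a Markovnikov addition.
   - Hydroiodination of 5 with HI generated from NaI, Me3SiCl and water in MeCN should give 2-iodoprop-2-en-1-ol F5.
   - t-BuLi (3 equiv, Et2O, −78 °C) deprotonates the hydroxyl and exchanges iodine for lithium to give lithium 2-lithioprop-2-en-1-olate F6.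
   - The carbanion of F6 is stannylated by Bu3SnCl, and aqueous work-up should return 6 as a single regioisomer.

**Further compounds**
F1 | step 5 | 2-{2-(isobutyryloxy)-4-[(isobutyryloxy)methyl]phenyl}allyl acetate | CC(=O)OCC(=C)c1ccc(COC(=O)C(C)C)cc1OC(=O)C(C)C
F2 | step 5 | racemic [2-{2-(isobutyryloxy)-4-[(isobutyryloxy)methyl]phenyl}oxiran-2-yl]methyl acetate | CC(=O)OCC1(c2ccc(COC(=O)C(C)C)cc2OC(=O)C(C)C)CO1
F3 | step 4 | 5-(hydroxymethyl)-2-(prop-1-en-2-yl)phenol | CC(=C)c1ccc(CO)cc1O
F4 | step 4 | 5-[(isobutyryloxy)methyl]-2-(prop-1-en-2-yl)phenyl isobutyrate | CC(=C)c1ccc(COC(=O)C(C)C)cc1OC(=O)C(C)C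
F5 | step 3 | 2-iodoprop-2-en-1-ol | OCC(I)=C
F6 | step 3 | lithium 2-lithioprop-2-en-1-olate | [Li]OCC(=C)[Li]
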